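| flask | starting material | second substrate | solid reagent | free catalyst | temperature | remark | time |
|---|---|---|---|---|---|---|---|
| epsilon | 0.51 M | 1.02 M | 0.561 M | 1.1 mM | 60 °C | the very flask that is asked about, followed so far |  |
| theta | 0.51 M | 2 M | 0.561 M | 1.1 mM | 55 °C | run made earlier |  |
| flask | 0.51 M | 1.02 M | 0.561 M | 1.1 mM | 60 °C |  | 40 h |

| epsilon: time / h | epsilon: target / % | theta: time / h | theta: target / % |
|---|---|---|---|
| 5.00 | 3.0 | 1.50 | 0 |
| 10.0 | 5.7 | 3.00 | 0.3 |
| 15.0 | 7.5 | 6.00 | 1.8 |
| 20.0 | 8.6 | 10.0 | 2.7 |
| 25.0 | 8.9 | 20.0 | 5.3 |

(each reading ± 0.5 percentage points)

- solid reagent is a solid; its amount is given per volume of the solution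
- what is taken out of target is counted as made
- the earlier runs were read with a standard deviation of 0.5 percentage points
- at the start none of the solid reagent is in solution
- additions bring no volume worth counting

- south: at 40 h take out 90% of the target then present, then wait 20 h
- north: at 40 h raise the temperature by 15 K, then wait 20 h
- north-west: at 40 h add free catalyst, 100% of the amount charged, then wait 20 h
- north-east: change nothing and wait 20 h more

1. target, in percent of the starting material first charged, at 40 h
2. what to do for the largest gain in target; "none" if nothing gains more than 2 percentage points (south / north / north-west / north-east / none)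
3. target present, with what was taken out counted in, in percent of the starting material first charged, after north
4. target present, with what was taken out counted in, in percent of the starting material first charged, after north-west

1. Time pays less late than early in the epsilon run, which is the asked flask followed so far. The target gains 2.7 percentage points between 5.00 h and 10.0 h, but 0.3 points between 20.0 h and 25.0 h, while 91.1% of the starting material is not target. This stall is read here as loss of catalyst, an assumption the readings do not prove.

2. Free catalyst is the smallest charge, so its balance comes first. Let its live share of the charge fall as a pseudo-first-order loss. The target gained per hour is taken to follow that share, so equal stretches of time shrink the gains by equal factors.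

3. The gains of 2.7 points and 1.1 points, set 10.0 h apart, give a loss constant of 0.0898 /h. Summing the shrinking gains gives a first ceiling of 10.5%.

4. The weak link is the small gain, a difference of two readings that each carry 0.5 points. Wider stretches reforge it: the gains from 5.00 h to 15.0 h and from 15.0 h to 25.0 h are 4.5 points and 1.4 points, which give 0.117 /h. The catalyst yield, the fraction of the starting material that one charge of catalyst turns into target before it dies, is then 9.53%, as a reading.

5. This reckoning puts the flask at 9.42% at 40 h, with 0.11 points still to come, so north ends near 9.53%. A fresh charge over 20 h should add 8.6 points, which gives 18.0% after north-west. The catalyst yield belongs to this recipe: the theta run, with 2 M of second substrate at 55 °C, is still rising at 5.3%.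

6. The forecast gives 9.8%, north-west, 10% after north and 17.3% after north-west: “I read the stall as first-order catalyst death”. Its "now" stands 0.38 points above this reckoning, and its north-west figure 0.70 points below.

7. The flask gives 9.62% at 40 h.

    partner + catalyst intermediate A → free catalyst + target (k = 138 /M/h, Ea = 64.0 kJ/mol)
    solid reagent ⇌ partner, rate k2*(cs2 - [partner]) while solid is left; crystals form when [partner] > cs2 (solubility = 0.360 M, k = 0.265 /h)
    partner + catalyst intermediate B → free catalyst + second product (k = 130 /M/h, Ea = 62.0 kJ/mol)
    starting material + free catalyst ⇌ catalyst intermediate A (K = 1.67 /M, k = 152 /M/h, Ea = 49.0 kJ/mol, ΔH = −58.0 kJ/mol)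
    second substrate + free catalyst → spent catalyst (k = 0.440 /M/h, Ea = 75.0 kJ/mol)
    second substrate + free catalyst ⇌ catalyst intermediate B (K = 2.70 /M, k = 3990 /M/h, Ea = 41.0 kJ/mol, ΔH = −39.0 kJ/mol)
    (constants at 60 °C)

North-west is the best choice at 18.4%, a gain of 8.8 points, against 0.21 points for waiting, and north ends at 9.72%. In the flask at 40.0 h, spent catalyst stands at 98.2% of the catalyst charged, while 90.4% of the starting material is still free. The fresh charge returns 0.921 of the catalyst yield. The forecast would be wrong if that yield itself moved, as a neighbour flask shows: with 0.14 M of solid reagent, spent catalyst again reaches 98.0% at 40.0 h, yet the target stands at 4.01%, 0.421 of the catalyst yield.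

The earlier runs and the new flask were generated by integration on assumed constants; the scatter is artificial.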